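## Analysis of the target

The target is a germacranolide. Its core is a ten-membered carbocycle (C1–C10) with a trans-fused α-methylene-γ-butyrolactone across C6 (oxygen) and C7 (C11, with C12 as carbonyl and C13 as exocyclic methylene). The ring holds a Z-trisubstituted C4–C5 alkene (methyl C15 on C4) and an E-trisubstituted C9–C10 alkene (methyl C14 on C10).

There are five stereocentres: 1S, 3S, 6R, 7S and 8R. C6, C7 and C8 are contiguous: H6 and H7 are trans on the lactone, and the C8 oxygen is 1,3-anti to the C6 oxygen along C6–C7–C8. C1 and C3 form a 1,3-anti diol in which only the C3 oxygen is acetylated.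

Three oxygens are acylated differently (lactone at C6, tiglate at C8, acetate at C3) and the fourth (C1) is free, so any late protecting-group scheme is costly. The α-methylene lactone is a Michael acceptor and does not tolerate nucleophilic base. The tiglate and the allylic acetate can migrate or be cleaved. The Z C4–C5 alkene is the less stable isomer once C3 is a carbonyl.

The main difficulty is closing the strained ten-membered ring, in which nine of the ten ring atoms are sp2 or stereogenic, without disturbing these groups.

The strategy rests on the C1(OH)–C2–C3(OAc) unit. C2 is the only methylene of the ring and lies between two oxygenated carbons, so C2–C3 is an aldol bond. An anti diol monoester is exactly what an aldehyde-mediated hydride shift from the C3 oxygen to a C1 ketone leaves behind.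

## Retrosynthetic reasoning

**C1–H and acetyl–O3.** These two bonds are cut together. Target 29 goes back to the 3-hydroxy-1-ketone 27 and acetaldehyde 28. A 1,3-diol precursor is avoided because its two secondary allylic hydroxyls could not be told apart. The forward Evans–Tishchenko reaction must deliver hydride to C1 from the C3 oxygen (1,3-anti) and leave the acyl group on that oxygen.

**C2–C3.** In 27 this is the aldol bond, the only ring bond between a ketone and a carbinol. Cutting it opens the ring to the seco compound 24: a bromomethyl ketone at C1/C2, a Z-enal at C3, lactone and tiglate complete. Cuts at C7–C8, C8–C9 or C1–C2 would leave several oxygens to be unmasked and acylated after ring formation. Here nothing but the final reduction follows. The forward step must turn the C–Br bond into enolate 25, close the ring to aldolate 26, set C3 and spare the enal.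

**Functional-group changes to 24.** The labile Z-enal is made last, from allylic alcohol 23, which comes from silyl ether 22. The bromine of 22 is placed on the C2 methyl of methyl enone 20 through silyl dienol ether 21. Bromination precedes aldehyde formation because enolising conditions would scramble a Z-enal.

**C9=C10.** This bond of 20 is a Wittig bond between the α-acyloxy aldehyde 18 and the stabilised ylide 19. The E geometry is fixed before the ring exists. Aldehyde 18 comes from PMB ether 16 through alcohol 17.

**C8–O.** The tiglate of 16 is cut between C8 and oxygen, not at the acyl carbon. The pieces are tiglic acid 15 and alcohol 14, which has the opposite configuration at C8. This cut is chosen because the C7–C8 bond-forming reaction below delivers that epimer. A Mitsunobu esterification then inverts and acylates in one step.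

**C7–C8.** Alcohol 14 is cut into aldehyde 12 and bromobutenolide 11, joined forward by a Barbier allylation through allylmetal 13. This single step creates the α-methylene lactone in finished form and sets C7 and C8 from C6.

**C7=C11 of the butenolide.** Compound 11 is opened by a ring-closing metathesis transform to ester 10, which is made from dienol 8 and acid 9. This puts all lactone carbons on a C6 carbinol without any oxidation-state change.

**C5–C6 and the Z alkene.** Dienol 8 is the resolved enantiomer of racemate 7. The C5–C6 bond of 7 joins alkenyllithium 6 (from iodide 4) to acrolein 5. Iodide 4 is the silyl ether of 3, made from propargyl alcohol 1 by carbomagnesiation through chelate 2. That chelate fixes the Z geometry of C4–C5.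

## Alternatives that were turned down

**Alternative 1: ring contraction at C7–C8 (Wittig–Still).**
- Disconnection: the ring is first formed as a thirteen-membered ether and then contracted.
- Forward key step: n-BuLi (THF, −78 °C) exchanges a trialkyltin group on C8, which carries the ether oxygen. The α-alkoxy carbanion attacks C7 in a [2,3] shift across the O–C13–C11=C7 allyl unit and the O–C13 bond breaks. Carbocycle A1 results, with a free C8 hydroxyl and the C11=C13 methylene.
- For: one sigmatropic event makes the C7–C8 bond, both its stereocentres and the exocyclic alkene. The macrocycle closed beforehand is larger and less strained. The free C8 hydroxyl of A1 is ready for tigloylation, and no reducible carbonyl is present. On control of C7/C8 within the ring-forming step it is stronger than the chosen route, which must invert C8.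
- Against: the facial course depends on the conformation of a flexible thirteen-membered ring and on the C7=C11 geometry. The tin-bearing C8 stereocentre must be built and carried intact. A1 still has C12 at the alcohol level and three differently protected oxygens, so C12 oxidation, lactonisation onto O6, unmasking and acetylation at C3 and unmasking at C1 remain: about six steps after the ring exists.
- Comparison: the chosen strategy closes the ring with lactone and tiglate complete and ends one step later without a protecting group.

**Alternative 2: Claisen ring expansion at C1–C2.**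
- Disconnection: C1–C2, through a two-atom ring expansion.
- Forward key step: the lactone carbonyl (C3) of an eight-membered ring is methylenated with Cp2TiMe2. Heating the resulting enol ether drives a Claisen rearrangement: C1–C2 forms, O–C9 breaks, C3 becomes a ketone. The ten-membered dienone A2 results, with the E C9–C10 alkene and a silyl ether at C1.
- For: the step is unimolecular and needs no high dilution. Its chair transition state fixes the E alkene and relays chirality to C1. On entropy and on setting alkene geometry during ring formation it is stronger than the chosen route.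
- Against: the eight-membered Z-unsaturated lactone is itself a medium-ring problem. The migrating terminus C1 must be an enol silyl ether of defined geometry. A2 has its ketone at C3, conjugated with the Z alkene and prone to isomerisation, and the protected alcohol at C1. That is the reverse of the pattern an Evans–Tishchenko finish needs, so C3 must be reduced under separate control and acetylated. C12 oxidation, lactonisation and tigloylation at C8 still follow.
- Comparison: the chosen route sets the E alkene beforehand with a stabilised ylide and has the ketone at C1, so the last reduction places the acetate correctly.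

**Alternative 3: alkynyl Nozaki–Hiyama–Kishi closure at C8–C9.**
- Disconnection: C8–C9.
- Forward key step: CrCl2 (divalent chromium) with catalytic NiCl2 converts a C9 iodoalkyne into an alkynylchromium species that adds to the C8 aldehyde and closes cycloalkynol A3. The E C9–C10 alkene and C14 come later by hydroxyl-directed trans-hydroalumination and methylation at C10.
- For: chromium acetylides add only to aldehydes, and macrocyclisations of this kind are well established. On functional-group tolerance of the ring closure it is stronger than a samarium closure next to an enal. The hydroalumination gives a geometrically defined trisubstituted alkene.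
- Against: four collinear atoms (C8–C9≡C10–C1) inside a ten-membered ring that also holds a Z alkene make a strained cyclodecenyne. C8 is created in the ring closure without an obvious control element. Three steps are needed to turn the alkyne into the methyl-bearing alkene, and then the same oxidation, lactonisation and acylation sequence as in the other alternatives.
- Comparison: the chosen strategy has C8 fixed before cyclisation and needs one step after it.

Key step: step 15

Remark: locants C1–C15 follow germacrane numbering in every intermediate, acyclic ones included.

Assumption: the zinc Barbier addition of step 7 is taken to pass through the closed chair transition state, which gives the C8 alcohol epimeric to the target. Step 8 is built on this.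

## Route

Step 1
Reactants: 1 prop-2-yn-1-ol
Product: 3 (Z)-3-iodo-2-methylprop-2-en-1-ol, via alkenylmagnesium alkoxide 2 (not isolated)
Conditions: MeMgBr (3 equiv), CuI (10 mol%), Et2O, −10 °C to rt; then I2, −78 to 0 °C
Reagents that add atoms: methylmagnesium bromide, C[Mg]Br; iodine, II
Why: Copper-catalysed anti-carbomagnesiation of a propargylic alkoxide: methyl adds to C4 and magnesium to C5 inside an oxygen-chelated five-membered ring. Iodinolysis with retention places iodine cis to the CH2O group, which is the Z C4–C5 geometry of the target.

Step 2
Reactants: 3 (Z)-3-iodo-2-methylprop-2-en-1-ol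
Product: 4 (Z)-tert-butyl[(3-iodo-2-methylprop-2-en-1-yl)oxy]dimethylsilane
Conditions: TBSCl, imidazole, CH2Cl2, 0 °C to rt
Reagents that add atoms: tert-butyldimethylsilyl chloride, CC(C)(C)[Si](C)(C)Cl
Why: Standard silylation of a primary alcohol. The TBS ether survives organolithium, metathesis, zinc, Mitsunobu, DDQ and enolisation conditions and is removed at the end by acidic fluoride.

Step 3
Reactants: 4 (Z)-tert-butyl[(3-iodo-2-methylprop-2-en-1-yl)oxy]dimethylsilane; 5 acrolein
Product: 7 racemic (Z)-6-(tert-butyldimethylsilyloxy)-5-methylhexa-1,4-dien-3-ol, via (Z)-alkenyllithium 6 (not isolated)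
Conditions: t-BuLi (2.1 equiv), Et2O, −78 °C; then 5, −78 °C
Reagents that add atoms: none
Why: Iodine–lithium exchange with retention of alkene geometry, then 1,2-addition to the enal carbonyl forms C5–C6. At −78 °C in ether the silyl group stays on oxygen and conjugate addition does not compete. C6 is formed racemic.

Step 4
Reactants: 7 racemic (Z)-6-(tert-butyldimethylsilyloxy)-5-methylhexa-1,4-dien-3-ol
Product: 8 (3S,4Z)-6-(tert-butyldimethylsilyloxy)-5-methylhexa-1,4-dien-3-ol
Conditions: Candida antarctica lipase B (immobilised), vinyl acetate, hexane, 30 °C, stopped shortly after half conversion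
Reagents that add atoms: none
Why: Lipase-catalysed kinetic resolution of a vinyl carbinol. By the Kazlauskas rule the enantiomer with the larger (substituted alkenyl) group on the fast side, here 3R, is acetylated, and the 3S alcohol that becomes C6 is recovered. Running just past half conversion should secure its enantiopurity.

Step 5
Reactants: 8 (3S,4Z)-6-(tert-butyldimethylsilyloxy)-5-methylhexa-1,4-dien-3-ol; 9 2-(bromomethyl)acrylic acid
Product: 10 (3S,4Z)-6-(tert-butyldimethylsilyloxy)-5-methylhexa-1,4-dien-3-yl 2-(bromomethyl)acrylate
Conditions: DCC, 4-(dimethylamino)pyridine (cat.), CH2Cl2, 0 °C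
Reagents that add atoms: none
Why: Steglich esterification forms the acyl–oxygen bond, so C6 keeps its configuration. The neutral, cold conditions avoid ionisation of the bis-allylic carbinol and substitution of the allylic bromide.

Step 6
Reactants: 10 (3S,4Z)-6-(tert-butyldimethylsilyloxy)-5-methylhexa-1,4-dien-3-yl 2-(bromomethyl)acrylate
Product: 11 (5R)-3-(bromomethyl)-5-[(1Z)-3-(tert-butyldimethylsilyloxy)-2-methylprop-1-enyl]furan-2(5H)-one
Conditions: second-generation Grubbs catalyst (H2IMes)(PCy3)Cl2Ru=CHPh (5 mol%), CH2Cl2, 40 °C
Reagents that add atoms: none
Why: Ring-closing metathesis. The ruthenium carbene forms at the monosubstituted vinyl group and closes onto the 1,1-disubstituted acrylate to give the butenolide (C7=C11). The trisubstituted C4–C5 alkene is too hindered to take part and C6 is untouched.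

Step 7
Reactants: 11 (5R)-3-(bromomethyl)-5-[(1Z)-3-(tert-butyldimethylsilyloxy)-2-methylprop-1-enyl]furan-2(5H)-one; 12 2-[(4-methoxybenzyl)oxy]acetaldehyde
Product: 14 (6R,7R,8R)-trans-α-methylene lactone with C8 hydroxyl epimeric to the target, via allylzinc bromide 13 (not isolated)
Conditions: Zn dust, THF/sat. aq. NH4Cl, 0 °C to rt
Reagents that add atoms: none
Why: Zinc Barbier allylation of a 3-(bromomethyl)butenolide. The allylzinc reacts at its ring carbon C7 through a closed six-membered chair, on the face opposite the C6 substituent (trans lactone, C7 set) and with the aldehyde residue equatorial, away from the lactone ring. That places the C8 hydroxyl anti to C6, the epimer of the target at C8 that step 8 requires, and the allylic shift leaves the α-methylene lactone finished.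

Step 8
Reactants: 14 (6R,7R,8R)-trans-α-methylene lactone with C8 hydroxyl epimeric to the target; 15 tiglic acid
Product: 16 (6R,7S,8S)-lactone C8 tiglate with C9 PMB ether
Conditions: PPh3, DIAD, toluene, 0 °C to rt
Reagents that add atoms: none
Why: Mitsunobu esterification. SN2 displacement of the phosphorus-activated C8 oxygen by tiglate inverts C8 to the target configuration and installs the ester in one operation. The neutral conditions leave the α-methylene lactone and both ethers untouched.

Step 9
Reactants: 16 (6R,7S,8S)-lactone C8 tiglate with C9 PMB ether
Product: 17 (6R,7S,8S)-lactone C8 tiglate with free C9 hydroxyl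
Conditions: DDQ, CH2Cl2/pH 7 buffer, 0 °C
Reagents that add atoms: none
Why: Oxidative cleavage of the PMB ether by electron transfer from the electron-rich arene. The silyl ether, both esters and the alkenes are not oxidised, and the buffered neutral medium disfavours tiglate migration from O8 to O9.

Step 10
Reactants: 17 (6R,7S,8S)-lactone C8 tiglate with free C9 hydroxyl
Product: 18 (6R,7S,8S)-lactone C8 tiglate C9 aldehyde
Conditions: Dess–Martin periodinane, NaHCO3, CH2Cl2, 0 °C
Reagents that add atoms: none
Why: Dess–Martin oxidation of a primary alcohol under buffered, non-basic conditions. The α-acyloxy aldehyde is neither epimerised at C8 nor over-oxidised, and is used without storage.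

Step 11
Reactants: 18 (6R,7S,8S)-lactone C8 tiglate C9 aldehyde; 19 3-(triphenylphosphoranylidene)butan-2-one
Product: 20 (6R,7S,8R)-lactone with C8 tiglate and E methyl enone side chain
Conditions: toluene, 60 °C
Reagents that add atoms: none
Why: Wittig olefination with a ketone-stabilised, α-methyl ylide forms C9=C10 with E geometry (C8 trans to C1) under thermodynamic control. The activated α-acyloxy aldehyde reacts at moderate temperature, and the salt-free neutral ylide should not epimerise C8 or add to the methylene lactone.

Step 12
Reactants: 20 (6R,7S,8R)-lactone with C8 tiglate and E methyl enone side chain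
Product: 22 (6R,7S,8R)-lactone with C8 tiglate and E bromomethyl enone side chain, via trimethylsilyl dienol ether 21 (not isolated)
Conditions: TMSOTf, Et3N, CH2Cl2, −78 to 0 °C; then NBS, THF, −78 °C
Reagents that add atoms: N-bromosuccinimide, O=C1CCC(=O)N1Br
Why: Soft enolisation of the methyl ketone toward its only α-methyl (C2) gives the 2-silyloxy diene. Electrophilic bromination of that enol ether at its terminus puts bromine on C2 alone. Lactone and tiglate have no enolisable α-hydrogen, and the cold NBS is consumed by the far more nucleophilic enol ether before it can touch the C4–C5 alkene.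

Step 13
Reactants: 22 (6R,7S,8R)-lactone with C8 tiglate and E bromomethyl enone side chain
Product: 23 (6R,7S,8R)-bromomethyl enone with free C3 hydroxyl
Conditions: 48% aq. HF, MeCN, 0 °C
Reagents that add atoms: none
Why: Acidic fluoride cleavage of the primary TBS ether. The medium is free of base and amine, so the bromomethyl ketone, both esters and the methylene lactone persist.

Step 14
Reactants: 23 (6R,7S,8R)-bromomethyl enone with free C3 hydroxyl
Product: 24 (6R,7S,8R)-seco bromomethyl enone Z-enal
Conditions: Dess–Martin periodinane, NaHCO3, CH2Cl2, 0 °C; used at once
Reagents that add atoms: none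
Why: Dess–Martin oxidation of the Z allylic alcohol. The buffered, cold, short reaction gives acid or base no opportunity to isomerise the angelate-type Z-enal, which is carried straight into the ring closure.

Step 15
Reactants: 24 (6R,7S,8R)-seco bromomethyl enone Z-enal
Product: 27 (3S,6R,7S,8R)-3-hydroxy-1-ketone of the germacranolide, via samarium enolate 25 (not isolated), via samarium aldolate 26 (not isolated)
Conditions: SmI2 (2.0 equiv, 0.1 M in THF) added to 24 (0.005 M in THF), −78 °C; then sat. aq. NH4Cl
Reagents that add atoms: none
Why: Intramolecular samarium Reformatsky reaction, an aldol-type ring closure whose closest precedent is the SmI2-mediated medium-ring cyclisation of ω-formyl α-bromo ketones. Two one-electron transfers from divalent samarium break the C2–Br bond and give the trivalent samarium enolate 25, whose C2 terminus adds to the C3 aldehyde to form aldolate 26, protonated on work-up. The ten-membered ring closes in a 10-(enolendo)-exo-trig mode: both enolate carbons (C1, C2) end up in the ring and the aldehyde oxygen outside it. The new stereocentre C3 is under substrate control: samarium bridges the enolate and aldehyde oxygens in a six-membered chair with C4 equatorial, and the trans-fused lactone with the two planar trisubstituted alkenes is expected to let the chain ends meet only with C2 on the Si face of the aldehyde, which corresponds to 3S. The step needs chemoselectivity for the C–Br bond over the enal, the γ-acyloxy enone, the α-methylene lactone and the tiglate; this is secured by the much faster electron transfer to the α-bromo ketone, by adding exactly two equivalents of SmI2 to the dilute substrate at −78 °C so that no excess reductant is present, and by the absence of proton donors and HMPA. High dilution suppresses intermolecular aldol addition, and the cold, neutral medium keeps the Z geometry of C4–C5.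

Step 16
Reactants: 27 (3S,6R,7S,8R)-3-hydroxy-1-ketone of the germacranolide; 28 acetaldehyde
Product: 29 target (1S,3S,6R,7S,8R)-germacranolide CNP0319825.6
Conditions: 28 (10 equiv), SmI2 (0.3 equiv, premixed with 28), THF, −10 °C
Reagents that add atoms: none
Why: Evans–Tishchenko reduction. The trivalent samarium catalyst (formed from SmI2 and the aldehyde) holds the C3 oxygen, acetaldehyde and the C1 carbonyl in a six-membered chair, and the hydrogen of the former aldehyde carbon shifts as hydride to C1. Delivery from the C3 oxygen puts the new C1 hydroxyl anti to it (1S) and leaves the acetyl group on O3, so acetate, free hydroxyl and C1 configuration are set together while lactone, tiglate and alkenes stay inert.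

## Compound list

1 | prop-2-yn-1-ol (propargyl alcohol) | C#CCO | starting material
2 | (Z)-alkenylmagnesium alkoxide from the carbomagnesiation, magnesium on C5 cis to the CH2O group | Br[Mg]/C=C(/C)CO[Mg]Br | intermediate
3 | (Z)-3-iodo-2-methylprop-2-en-1-ol | OC/C(C)=C\I | intermediate
4 | (Z)-tert-butyl[(3-iodo-2-methylprop-2-en-1-yl)oxy]dimethylsilane | CC(C)(C)[Si](C)(C)OC/C(C)=C\I | intermediate
5 | acrolein | C=CC=O | starting material
6 | (Z)-3-(tert-butyldimethylsilyloxy)-2-methylprop-1-enyllithium | [Li]/C=C(/C)CO[Si](C)(C)C(C)(C)C | intermediate
7 | racemic (Z)-6-(tert-butyldimethylsilyloxy)-5-methylhexa-1,4-dien-3-ol | C=CC(O)/C=C(/C)CO[Si](C)(C)C(C)(C)C | intermediate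
8 | (3S,4Z)-6-(tert-butyldimethylsilyloxy)-5-methylhexa-1,4-dien-3-ol | C=C[C@H](O)/C=C(/C)CO[Si](C)(C)C(C)(C)C | intermediate
9 | 2-(bromomethyl)acrylic acid | C=C(CBr)C(=O)O | starting material
10 | (3S,4Z)-6-(tert-butyldimethylsilyloxy)-5-methylhexa-1,4-dien-3-yl 2-(bromomethyl)acrylate | C=C(CBr)C(=O)O[C@@H](C=C)/C=C(/C)CO[Si](C)(C)C(C)(C)C | intermediate
11 | (5R)-3-(bromomethyl)-5-[(1Z)-3-(tert-butyldimethylsilyloxy)-2-methylprop-1-enyl]furan-2(5H)-one | BrCC1=C[C@@H](/C=C(/C)CO[Si](C)(C)C(C)(C)C)OC1=O | intermediate
12 | 2-[(4-methoxybenzyl)oxy]acetaldehyde | COc1ccc(COCC=O)cc1 | starting material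
13 | allylzinc bromide derived from 11 (zinc on C13) | Br[Zn]CC1=C[C@@H](/C=C(/C)CO[Si](C)(C)C(C)(C)C)OC1=O | intermediate
14 | (6R,7R,8R)-trans-fused α-methylene-γ-butyrolactone: Z-CH=C(CH3)CH2OTBS on C6, CH(OH)CH2OPMB on C7, C8 epimeric to the target | C=C1C(=O)O[C@H](/C=C(/C)CO[Si](C)(C)C(C)(C)C)[C@H]1[C@@H](O)COCc1ccc(OC)cc1 | intermediate
15 | tiglic acid, (E)-2-methylbut-2-enoic acid | C/C=C(\C)C(=O)O | starting material
16 | (6R,7S,8S)-lactone of 14 with inverted C8 carrying the tiglate (target configuration), C9 PMB ether | C=C1C(=O)O[C@H](/C=C(/C)CO[Si](C)(C)C(C)(C)C)[C@H]1[C@H](OC(=O)/C(C)=C/C)COCc1ccc(OC)cc1 | intermediate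
17 | (6R,7S,8S)-lactone C8 tiglate with free C9 hydroxyl | C=C1C(=O)O[C@H](/C=C(/C)CO[Si](C)(C)C(C)(C)C)[C@H]1[C@H](OC(=O)/C(C)=C/C)CO | intermediate
18 | (6R,7S,8S)-lactone C8 tiglate C9 aldehyde | C=C1C(=O)O[C@H](/C=C(/C)CO[Si](C)(C)C(C)(C)C)[C@H]1[C@H](OC(=O)/C(C)=C/C)C=O | intermediate
19 | 3-(triphenylphosphoranylidene)butan-2-one | CC(=O)C(C)=P(c1ccccc1)(c1ccccc1)c1ccccc1 | starting material
20 | (6R,7S,8R)-lactone with C8 tiglate and (E)-CH=C(CH3)C(=O)CH3 on C8, C3 TBS ether | C=C1C(=O)O[C@H](/C=C(/C)CO[Si](C)(C)C(C)(C)C)[C@H]1[C@H](OC(=O)/C(C)=C/C)/C=C(\C)C(C)=O | intermediate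
21 | trimethylsilyl dienol ether of 20 (C1–O–Si, C1=C2) | C=C1C(=O)O[C@H](/C=C(/C)CO[Si](C)(C)C(C)(C)C)[C@H]1[C@H](OC(=O)/C(C)=C/C)/C=C(\C)C(=C)O[Si](C)(C)C | intermediate
22 | (6R,7S,8R)-lactone with C8 tiglate and (E)-CH=C(CH3)C(=O)CH2Br, C3 TBS ether | C=C1C(=O)O[C@H](/C=C(/C)CO[Si](C)(C)C(C)(C)C)[C@H]1[C@H](OC(=O)/C(C)=C/C)/C=C(\C)C(=O)CBr | intermediate
23 | (6R,7S,8R)-bromomethyl enone with free C3 hydroxyl | C=C1C(=O)O[C@H](/C=C(/C)CO)[C@H]1[C@H](OC(=O)/C(C)=C/C)/C=C(\C)C(=O)CBr | intermediate
24 | (6R,7S,8R)-seco bromomethyl enone Z-enal: trans α-methylene lactone with (Z)-CH=C(CH3)CHO on C6 and CH(O-tigloyl)-(E)-CH=C(CH3)C(=O)CH2Br on C7 | C=C1C(=O)O[C@H](/C=C(/C)C=O)[C@H]1[C@H](OC(=O)/C(C)=C/C)/C=C(\C)C(=O)CBr | intermediate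
25 | trivalent samarium enolate of 24 (O–Sm on C1, C1=C2) | C=C1C(=O)O[C@H](/C=C(/C)C=O)[C@H]1[C@H](OC(=O)/C(C)=C/C)/C=C(\C)C(=C)O[Sm](I)I | intermediate
26 | trivalent samarium aldolate of the closed ten-membered ring (O–Sm on C3) | C=C1C(=O)O[C@@H]2/C=C(/C)[C@@H](O[Sm](I)I)CC(=O)/C(C)=C/[C@@H](OC(=O)/C(C)=C/C)[C@@H]12 | intermediate
27 | (3S,6R,7S,8R)-3-hydroxy-1-ketone of the germacranolide skeleton, lactone and tiglate complete | C=C1C(=O)O[C@@H]2/C=C(/C)[C@@H](O)CC(=O)/C(C)=C/[C@@H](OC(=O)/C(C)=C/C)[C@@H]12 | intermediate
28 | acetaldehyde | CC=O | starting material
29 | CNP0319825.6, (1S,3S,6R,7S,8R)-3-acetoxy-1-hydroxy-8-tigloyloxy germacra-4Z,9E,11(13)-trien-12,6-olide | C=C1C(=O)O[C@@H]2/C=C(/C)[C@@H](OC(C)=O)C[C@H](O)/C(C)=C/[C@@H](OC(=O)/C(C)=C/C)[C@@H]12 | target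

## Step count and least certain steps

Total step count: 16. Longest linear sequence: 16 steps (1 to 29). Compounds 5, 9, 12, 15, 19 and 28 are bought and enter directly.

**Step 15 (key step).**
- What may go wrong: protonation of the enolate without ring closure, because transannular strain slows the C2–C3 bond formation; poor facial selectivity at C3, because the preference rests on a conformational model of the seco chain; electron transfer to the enal or the γ-acyloxy enone if reductant accumulates.
- Fallback: take the reductant out of the ring closure and put C3 under reagent control. It sets out from methyl enone 20. Aqueous HF in MeCN frees the C3 alcohol to give the hydroxy methyl enone F1. Buffered Dess–Martin oxidation gives the methyl ketone Z-enal F2. F2 is cyclised at high dilution through its boron enolate (Ipc2BCl of the antipode that directs C2 to the Si face of the aldehyde, Et3N, Et2O, −78 °C, non-oxidative work-up). This returns to the route at 27.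

**Step 8.**
- What may go wrong: elimination across C7–C8 or failure of the displacement, because the carbinol is flanked by the branched C7 and tiglic acid is a weak Mitsunobu acid.
- Fallback: separate inversion from acylation. It sets out from 14. Mitsunobu reaction with the much more acidic chloroacetic acid (PPh3, DIAD) gives the inverted chloroacetate F3. Thiourea with NaHCO3 removes the chloroacetyl group under neutral conditions to give the C8 alcohol of target configuration F4. Yamaguchi esterification with tiglic acid 15 (2,4,6-trichlorobenzoyl chloride, Et3N, then 4-(dimethylamino)pyridine) returns to the route at 16.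
- If the Barbier addition of step 7 delivered F4 directly, the same acylation would be used without any inversion.

**Step 12.**
- What may go wrong: enolisation toward C14 or C8 (extended dienol ether) in place of C2, or electrophilic bromination of the electron-rich C4–C5 alkene.
- Fallback: bring the halogen in with the ylide. It sets out from aldehyde 18. The chloro ylide 1-chloro-3-(triphenylphosphoranylidene)butan-2-one F5 is made from ethyltriphenylphosphonium bromide, base and chloroacetyl chloride. Its Wittig reaction with 18 gives the chloromethyl enone F6. Halide exchange with NaBr in acetone returns to the route at 22.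

**Step 16.**
- What may go wrong: retro-aldol opening of the strained β-hydroxy ketone on the Lewis-acidic samarium; slow hydride transfer to the conjugated C1 ketone; acetyl migration from O3 to O1.
- Fallback: acylate and reduce separately. It sets out from 27. Acetylation (Ac2O, pyridine, 0 °C) gives the 3-acetoxy-1-ketone F7. Reagent-controlled 1,2-reduction with the (R)-methyl CBS catalyst, (R)-1-methyl-3,3-diphenyltetrahydro-1H,3H-pyrrolo[1,2-c][1,3,2]oxazaborole, and catecholborane at −78 °C should give the 1S alcohol. This returns to the route at 29.

## Further compounds

F1 | step 15 | hydroxy methyl enone (20 without the silyl group) | C=C1C(=O)O[C@H](/C=C(/C)CO)[C@H]1[C@H](OC(=O)/C(C)=C/C)/C=C(\C)C(C)=O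
F2 | step 15 | methyl ketone Z-enal (24 with CH3 in place of CH2Br) | C=C1C(=O)O[C@H](/C=C(/C)C=O)[C@H]1[C@H](OC(=O)/C(C)=C/C)/C=C(\C)C(C)=O
F3 | step 8 | C8-inverted chloroacetate of 14 | C=C1C(=O)O[C@H](/C=C(/C)CO[Si](C)(C)C(C)(C)C)[C@H]1[C@H](OC(=O)CCl)COCc1ccc(OC)cc1
F4 | step 8 | C8 alcohol of target configuration (C8 epimer of 14) | C=C1C(=O)O[C@H](/C=C(/C)CO[Si](C)(C)C(C)(C)C)[C@H]1[C@H](O)COCc1ccc(OC)cc1
F5 | step 12 | 1-chloro-3-(triphenylphosphoranylidene)butan-2-one | CC(C(=O)CCl)=P(c1ccccc1)(c1ccccc1)c1ccccc1
F6 | step 12 | chloromethyl enone (22 with Cl in place of Br) | C=C1C(=O)O[C@H](/C=C(/C)CO[Si](C)(C)C(C)(C)C)[C@H]1[C@H](OC(=O)/C(C)=C/C)/C=C(\C)C(=O)CCl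
F7 | step 16 | 3-acetoxy-1-ketone (O-acetyl 27) | C=C1C(=O)O[C@@H]2/C=C(/C)[C@@H](OC(C)=O)CC(=O)/C(C)=C/[C@@H](OC(=O)/C(C)=C/C)[C@@H]12
A1 | alternative 1 | ten-membered carbocycle with free C8 hydroxyl and C11–C13 methylene from the [2,3] ring contraction | C=C(CO[Si](C)(C)C(C)(C)C)[C@H]1[C@H](O[Si](C)(C)C(C)(C)C)/C=C(/C)[C@@H](OCc2ccc(OC)cc2)C[C@H](O[Si](C(C)C)(C(C)C)C(C)C)/C(C)=C/[C@H]1O
A2 | alternative 2 | ten-membered C3 dienone with C1 silyl ether from the Claisen ring expansion | C=C(CO[Si](CC)(CC)CC)[C@H]1[C@H](O[Si](CC)(CC)CC)/C=C(/C)C(=O)C[C@H](O[Si](C)(C)C(C)(C)C)/C(C)=C/[C@H]1OCc1ccc(OC)cc1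
A3 | alternative 3 | ten-membered cyclodec-4-en-9-yn-8-ol from the alkynylchromium ring closure | C=C(CO[Si](CC)(CC)CC)[C@H]1[C@H](O[Si](CC)(CC)CC)/C=C(/C)[C@@H](OCc2ccc(OC)cc2)C[C@H](O[Si](C(C)C)(C(C)C)C(C)C)C#C[C@H]1O
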